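Assumption 1: the SMILES is read literally, so the C4 hydroxyl and the epoxide oxygen lie on opposite faces of the six-membered ring (ring-A locants 4S,5S,6R; systematic 1R,5S,6S), and the route is built for this anti arrangement.
Assumption 2: the sense of induction of the cinchona-ammonium catalyst on dienone 5 cannot be predicted with confidence; the pseudo-enantiomer that favours the required arm is used in step 3.

## The problem

The target has a carbocyclic ring A (C1 ketone, C2 bearing the amide nitrogen, C3 =CH, C4 tertiary carbinol, C5 and C6 the oxirane carbons), fused to oxirane ring B. It carries two all-E trienamide chains; the lower one, attached through carbon to C4, ends in the acidic 2-amino-3-hydroxycyclopent-2-enone ring C. The three stereocentres C4, C5 and C6 are contiguous, with the C4 hydroxyl anti to the oxirane oxygen and the C4 chain syn to it. This anti relation is the hard part. A carbon nucleophile adds to the C4 carbonyl of an epoxy ketone from the face opposite the oxirane, and a hydroxyl-directed epoxidation of a quinol delivers oxygen next to the hydroxyl. Both give the syn isomer, and a tertiary carbinol cannot be inverted afterwards. C4 is the only stereocentre outside the oxirane; it can steer the oxirane to the required face if its oxygen carries a bulky silyl group and its carbon substituent is slender. The trienamides, the enamide, ring C and the epoxy ketone will not tolerate strong acid, strong base, electrophilic halogen or light, and the free C4 alkoxide, being anti to the oxirane, is set up for Payne rearrangement. The chains must therefore arrive late and under near-neutral conditions.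

The feature that makes the key step possible: with the nitrogen on C2 and the oxirane oxygen removed, ring A is a 4,4-disubstituted cyclohexa-2,5-dienone with a mirror plane through O=C1 and C4. C2=C3 and C5=C6 are then enantiotopic arms. In the target one arm is the oxirane and the other is the enamide, so a single arm-selective epoxidation can create C4, C5 and C6 together and leave the other arm as an enone whose α-carbon C2 accepts nitrogen.

## Retrosynthesis

**Lower chain, C5'–C6' bond (chain numbered from its amide carbonyl).** Target 23 is cut into vinylstannane 14 and bromodienamide 22. This cut leaves only a two-carbon unit on the core, which can come from an ethynyl group, and keeps acidic ring C in a fragment that never meets fluoride, iodine or copper. The forward reaction must join two alkenyl carbons with retention of both geometries under neutral conditions (Stille coupling).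

**Vinylstannane to alkyne.** 14 comes from terminal alkyne 13 by syn hydrostannation with tin at the terminus, and 13 from the doubly silylated 12 by fluoride. The alkyne is carried as its triisopropylsilyl derivative because a free alkyne would interfere with iodination and with copper catalysis.

**C2–N bond.** 12 is cut into iodoenone 7 and primary trienamide 11. Cutting the acyl C–N bond instead would require a free 2-aminoenone, and starting from an aromatic amine leads back to the sequence that gives the wrong C4 epimer (Alternative 1). The forward reaction is a vinylic C–N coupling with a complete polyene amide; 7 comes from enone 6 by α-iodination at C2, the only enone α-CH in the molecule.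

**Oxirane C5–O and C6–O bonds (key).** 6 is traced to the achiral, mirror-symmetric dienone 5. The forward step must pick one of two enantiotopic arms and the face anti to the silyloxy group, and must stop after one oxygen transfer. The precursor has no stereocentre; the product has all three.

**C4–C(sp) bond.** 5 comes from quinol 4 by silylation, and 4 from benzoquinone 2 and acetylide 3 (from alkyne 1). The ethynyl group is chosen because its rod shape leaves the face opposite the silyloxy group open in the key step.

**Upper chain.** Amide 11 comes from ester 10, which is cut at C4=C5 into enal 8 and phosphonate 9 (E-selective Horner–Wadsworth–Emmons olefination).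

**Lower fragment.** 22 is cut at its amide bond into acid 20 (via chloride 21) and aminocyclopentenone hydrochloride 17. 20 comes from bromodienal 19 and that from glutaconaldehyde salt 18; 17 comes from nitro dione 16 and that from dione 15.

## Roads not taken

Alternative 1: the obvious route cuts the C4–chain bond last. An anilide of 2,5-dimethoxyaniline is oxidised to the amido quinone monoketal A1, epoxidised asymmetrically to A2, and a metalated vinylstannane is added to the C4 carbonyl to give A3. The weakness is structural: the nucleophile enters opposite the oxirane, so the hydroxyl of A3 ends up syn to it, which is the C4 epimer of what this target needs, and a tertiary centre cannot be corrected. The chosen plan reverses the order: the C4 substituents are in place first and the peroxide enters anti to the silyloxy group.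

Alternative 2: the C4–O and C1=O bonds are traced to a peroxide bridge. Diene A4 would take up singlet oxygen in a [4+2] cycloaddition, the remaining ring alkene would be epoxidised anti to the peroxide bridge, and a Kornblum–DeLaMare rearrangement would give A5 with the anti relation fixed by mechanism. The two bridgeheads differ, however, so the bicyclic peroxide is chiral and racemic rather than meso; a chiral base could only resolve it, losing half the material. A5 also lacks both the C2=C3 unsaturation and the nitrogen, so more steps follow than from 6.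

Alternative 3: both arms of 5 are epoxidised anti to the silyloxy group to give the meso bis-epoxide A6, which is then desymmetrised by enantioselective azide opening at C2 with loss of water to give azidoenone A7. This spends two oxidations and discards one oxygen. It needs α-regioselective and arm-selective opening of an α-keto epoxide, whereas catalytic asymmetric azidolysis is established only for simple meso epoxides. A reductive azide-to-amide step next to an enone is then still required. In the chosen plan the stereo-defining event is the C–O bond formation itself and each arm is used once.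

Key step: step 3

## Route

Step 1
Reactants: 1 (triisopropylsilyl)acetylene; 2 1,4-benzoquinone
Product: 4 4-hydroxy-4-[(triisopropylsilyl)ethynyl]cyclohexa-2,5-dien-1-one, via lithium (triisopropylsilyl)acetylide 3 (not isolated)
Conditions: 1, n-BuLi, THF, −78 °C; cannulated into 2 (1.3 equiv), THF, −78 °C; aq NH4Cl
Reagents that add atoms: none
Why: 1,2-addition of a lithium acetylide to one quinone carbonyl gives the p-quinol; inverse addition at low temperature favours the mono-adduct because its alkoxide deactivates the second carbonyl. The product is achiral.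

Step 2
Reactants: 4 4-hydroxy-4-[(triisopropylsilyl)ethynyl]cyclohexa-2,5-dien-1-one
Product: 5 4-[(triethylsilyl)oxy]-4-[(triisopropylsilyl)ethynyl]cyclohexa-2,5-dien-1-one
Conditions: Et3SiOTf, 2,6-lutidine, CH2Cl2, −78 → 0 °C
Reagents that add atoms: triethylsilyl trifluoromethanesulfonate, CC[Si](CC)(CC)OS(=O)(=O)C(F)(F)F
Why: Silyl triflate silylation of a hindered tertiary alcohol under non-acidic conditions (no dienone–phenol rearrangement); the silyl ether removes the syn-directing hydroxyl and becomes the bulky group that steers step 3.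

Step 3
Reactants: 5 4-[(triethylsilyl)oxy]-4-[(triisopropylsilyl)ethynyl]cyclohexa-2,5-dien-1-one
Product: 6 (1R,5R,6S)-5-[(triethylsilyl)oxy]-5-[(triisopropylsilyl)ethynyl]-7-oxabicyclo[4.1.0]hept-3-en-2-one
Conditions: tBuOOH (1.1 equiv), N-benzylcinchoninium or N-benzylcinchonidinium chloride (10 mol %, the one that leads to the 1R,5R,6S series), 0.1 M aq NaOH, toluene, 0 °C, stopped short of full conversion
Reagents that add atoms: tert-butyl hydroperoxide, CC(C)(C)OO
Why: Proposed new method: a chiral-ammonium phase-transfer Weitz–Scheffer epoxidation is used to choose between the two enantiotopic enone arms of prochiral dienone 5; the closest known reactions are the cinchona-ammonium-catalysed enantioselective epoxidation of 4,4-dialkoxycyclohexa-2,5-dienones (same ring and bond, but only π-face selection) and the anti-selective alkaline epoxidation of 4-silyloxycyclohex-2-enones. Mechanism (ring-A locants): tert-butylperoxide anion, ion-paired with the cinchona-ammonium cation, adds to C5 next to C4, and the resulting enolate carbon C6 displaces tert-butoxide from the proximal peroxide oxygen in a 3-exo-tet closure, so the oxirane is necessarily cis-fused. Face control comes from the substrate: attack is antiperiplanar to the C4–O bond and away from the triethylsilyl group, while the rod-like alkynyl group leaves the other face open, placing the oxirane trans to the silyloxy group and fixing C5 and C6 relative to C4. Arm control comes from the catalyst: the cation prefers one π-face of a ring enone, and in 5 that face coincides with the substrate-allowed face in only one arm, so that arm is matched and the other mismatched; this choice alone makes C4 a stereocentre without any bond to it being formed. Three selectivities are needed: anti face (secured by the size difference between OSiEt3 and the alkyne), one arm (catalyst), and mono- rather than bis-epoxidation (limited oxidant and conversion). The last should help purity, because the minor enantiomer of 6 still carries the catalyst-matched alkene and should be drained into the separable meso bis-epoxide (compound A6 of Alternative 3).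

Step 4
Reactants: 6 (1R,5R,6S)-5-[(triethylsilyl)oxy]-5-[(triisopropylsilyl)ethynyl]-7-oxabicyclo[4.1.0]hept-3-en-2-one
Product: 7 (1R,5R,6S)-3-iodo-5-[(triethylsilyl)oxy]-5-[(triisopropylsilyl)ethynyl]-7-oxabicyclo[4.1.0]hept-3-en-2-one
Conditions: I2, pyridine–CH2Cl2 (1:1), DMAP (cat.), 0 °C → rt, dark
Reagents that add atoms: iodine, II
Why: α-Iodination of an enone by amine addition, iodination of the enolate and elimination, a reaction well used on 4-silyloxy-5,6-epoxycyclohex-2-enones; C2 is the only enone α-CH. The silyl ether, silylalkyne and oxirane are inert, and no stereocentre is touched (C4 is quaternary).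

Step 5
Reactants: 8 (E)-4-methylpent-2-enal; 9 triethyl 4-phosphonocrotonate
Product: 10 ethyl (2E,4E,6E)-8-methylnona-2,4,6-trienoate
Conditions: LiN(SiMe3)2, THF, −78 → 0 °C
Reagents that add atoms: none
Why: Vinylogous Horner–Wadsworth–Emmons olefination; the stabilised phosphonate anion should give the new C4=C5 bond E, and the two existing E alkenes are carried through.

Step 6
Reactants: 10 ethyl (2E,4E,6E)-8-methylnona-2,4,6-trienoate
Product: 11 (2E,4E,6E)-8-methylnona-2,4,6-trienamide
Conditions: Me3Al, NH4Cl, toluene, 0 → 50 °C; cold dilute HCl work-up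
Reagents that add atoms: ammonium chloride, [NH4+].[Cl-]
Why: Aminolysis of an ester by an aluminium amide made in the flask (Weinreb-type amidation); 1,2-attack at the activated ester carbonyl is preferred over conjugate addition, so the triene geometry is retained.

Step 7
Reactants: 7 (1R,5R,6S)-3-iodo-5-[(triethylsilyl)oxy]-5-[(triisopropylsilyl)ethynyl]-7-oxabicyclo[4.1.0]hept-3-en-2-one; 11 (2E,4E,6E)-8-methylnona-2,4,6-trienamide
Product: 12 (2E,4E,6E)-8-methyl-N-{(1R,5R,6S)-2-oxo-5-[(triethylsilyl)oxy]-5-[(triisopropylsilyl)ethynyl]-7-oxabicyclo[4.1.0]hept-3-en-3-yl}nona-2,4,6-trienamide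
Conditions: CuI (10 mol %), N,N-dimethylglycine (20 mol %), Cs2CO3, 1,4-dioxane, 50 °C, dark
Reagents that add atoms: none
Why: Copper-catalysed vinylic amidation (Goldberg-type) of an activated vinyl iodide with a primary amide, forming the C2–N bond with the alkene in place; the non-nucleophilic amino-acid ligand avoids amine attack on the enone or oxirane, and the quaternary C4 blocks enolisation or aromatisation. The bulky alkynylsilane is inert to copper.

Step 8
Reactants: 12 (2E,4E,6E)-8-methyl-N-{(1R,5R,6S)-2-oxo-5-[(triethylsilyl)oxy]-5-[(triisopropylsilyl)ethynyl]-7-oxabicyclo[4.1.0]hept-3-en-3-yl}nona-2,4,6-trienamide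
Product: 13 (2E,4E,6E)-N-[(1R,5R,6S)-5-ethynyl-5-hydroxy-2-oxo-7-oxabicyclo[4.1.0]hept-3-en-3-yl]-8-methylnona-2,4,6-trienamide
Conditions: Bu4NF (3 equiv), AcOH (3 equiv), THF, 0 °C → rt
Reagents that add atoms: none
Why: Fluoride cleaves both the O–Si and the C(sp)–Si bond; acetic acid keeps the C4 alkoxide protonated, because that alkoxide is anti to the oxirane and could otherwise undergo Payne rearrangement.

Step 9
Reactants: 13 (2E,4E,6E)-N-[(1R,5R,6S)-5-ethynyl-5-hydroxy-2-oxo-7-oxabicyclo[4.1.0]hept-3-en-3-yl]-8-methylnona-2,4,6-trienamide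
Product: 14 (2E,4E,6E)-N-{(1R,5R,6S)-5-hydroxy-2-oxo-5-[(E)-2-(tributylstannyl)ethenyl]-7-oxabicyclo[4.1.0]hept-3-en-3-yl}-8-methylnona-2,4,6-trienamide
Conditions: Bu3SnH (1.2 equiv, slow addition), PdCl2(PPh3)2 (3 mol %), THF, 0 °C, dark
Reagents that add atoms: tributyltin hydride, CCCC[SnH](CCCC)CCCC
Why: Palladium-catalysed syn hydrostannation of a terminal alkyne; the fully substituted propargylic carbon sends tin to the terminus, giving the E stannane. Terminal alkynes react much faster than enones under these conditions, which is what the chemoselectivity relies on.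

Step 10
Reactants: 15 cyclopentane-1,3-dione
Product: 16 2-nitrocyclopentane-1,3-dione (enol form 3-hydroxy-2-nitrocyclopent-2-en-1-one)
Conditions: fuming HNO3, Et2O, 0 °C → rt
Reagents that add atoms: nitric acid, O[N+](=O)[O-]
Why: Electrophilic nitration at the doubly activated C2 of a cyclic 1,3-dione (enol nitration).

Step 11
Reactants: 16 2-nitrocyclopentane-1,3-dione
Product: 17 2-amino-3-hydroxycyclopent-2-en-1-one hydrochloride
Conditions: H2 (1 atm), Pd/C, MeOH, HCl (1.1 equiv), rt
Reagents that add atoms: hydrogen chloride, Cl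
Why: Catalytic hydrogenation of the nitro group; isolating the hydrochloride prevents self-condensation of the α-amino dione.

Step 12
Reactants: 18 glutaconaldehyde potassium salt
Product: 19 (2E,4E)-5-bromopenta-2,4-dienal
Conditions: PPh3, Br2, CH2Cl2, 0 °C; then 18, 0 °C → rt
Reagents that add atoms: bromine, BrBr
Why: Deoxybromination of the vinylogous enolate oxygen by the bromophosphonium salt made in the flask; the push–pull dienal settles into the E,E geometry.

Step 13
Reactants: 19 (2E,4E)-5-bromopenta-2,4-dienal
Product: 20 (2E,4E)-5-bromopenta-2,4-dienoic acid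
Conditions: NaClO2, NaH2PO4, 2-methylbut-2-ene, tBuOH–H2O, 0 °C → rt
Reagents that add atoms: sodium chlorite, [Na+].[O-]Cl=O
Why: Pinnick oxidation of an unsaturated aldehyde to the acid; the alkene scavenger removes hypochlorous acid, so the bromodiene is untouched.

Step 14
Reactants: 20 (2E,4E)-5-bromopenta-2,4-dienoic acid; 17 2-amino-3-hydroxycyclopent-2-en-1-one hydrochloride
Product: 22 (2E,4E)-5-bromo-N-(2-hydroxy-5-oxocyclopent-1-en-1-yl)penta-2,4-dienamide, via (2E,4E)-5-bromopenta-2,4-dienoyl chloride 21 (not isolated)
Conditions: (COCl)2, DMF (cat.), CH2Cl2, 0 °C → rt, evaporate; then 17, Et3N, DMF–CH2Cl2, −20 °C → rt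
Reagents that add atoms: none
Why: Acid chloride acylation of the liberated amine; any enol O-acylation should revert to the more stable amide by O-to-N acyl shift, giving the vinylogous-acid amide.

Step 15
Reactants: 14 (2E,4E,6E)-N-{(1R,5R,6S)-5-hydroxy-2-oxo-5-[(E)-2-(tributylstannyl)ethenyl]-7-oxabicyclo[4.1.0]hept-3-en-3-yl}-8-methylnona-2,4,6-trienamide; 22 (2E,4E)-5-bromo-N-(2-hydroxy-5-oxocyclopent-1-en-1-yl)penta-2,4-dienamide
Product: 23 (2E,4E,6E)-N-[(1R,5S,6S)-5-hydroxy-5-{(1E,3E,5E)-7-[(2-hydroxy-5-oxocyclopent-1-en-1-yl)amino]-7-oxohepta-1,3,5-trien-1-yl}-2-oxo-7-oxabicyclo[4.1.0]hept-3-en-3-yl]-8-methylnona-2,4,6-trienamide (target)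
Conditions: PdCl2(MeCN)2 (5 mol %), DMF, rt, dark
Reagents that add atoms: none
Why: Stille coupling of an alkenylstannane with an alkenyl bromide under ligand-free neutral conditions, with retention at both alkenes, completing the E,E,E-triene; no stereocentre is involved (the C4 descriptor changes from R to S only because CIP priorities change).

## Compound list

1 | (triisopropylsilyl)acetylene | C#C[Si](C(C)C)(C(C)C)C(C)C | starting material
2 | 1,4-benzoquinone | O=C1C=CC(=O)C=C1 | starting material
3 | lithium (triisopropylsilyl)acetylide | [Li]C#C[Si](C(C)C)(C(C)C)C(C)C | intermediate (not isolated)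
4 | 4-hydroxy-4-[(triisopropylsilyl)ethynyl]cyclohexa-2,5-dien-1-one | O=C1C=CC(O)(C#C[Si](C(C)C)(C(C)C)C(C)C)C=C1 | intermediate
5 | 4-[(triethylsilyl)oxy]-4-[(triisopropylsilyl)ethynyl]cyclohexa-2,5-dien-1-one | O=C1C=CC(O[Si](CC)(CC)CC)(C#C[Si](C(C)C)(C(C)C)C(C)C)C=C1 | intermediate
6 | (1R,5R,6S)-5-[(triethylsilyl)oxy]-5-[(triisopropylsilyl)ethynyl]-7-oxabicyclo[4.1.0]hept-3-en-2-one | C1=C[C@@](O[Si](CC)(CC)CC)(C#C[Si](C(C)C)(C(C)C)C(C)C)[C@H]2O[C@H]2C1=O | intermediate
7 | (1R,5R,6S)-3-iodo-5-[(triethylsilyl)oxy]-5-[(triisopropylsilyl)ethynyl]-7-oxabicyclo[4.1.0]hept-3-en-2-one | IC1=C[C@@](O[Si](CC)(CC)CC)(C#C[Si](C(C)C)(C(C)C)C(C)C)[C@H]2O[C@H]2C1=O | intermediate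
8 | (E)-4-methylpent-2-enal | CC(C)/C=C/C=O | starting material
9 | triethyl 4-phosphonocrotonate (ethyl (E)-4-(diethoxyphosphoryl)but-2-enoate) | CCOC(=O)/C=C/CP(=O)(OCC)OCC | starting material
10 | ethyl (2E,4E,6E)-8-methylnona-2,4,6-trienoate | CC(C)/C=C/C=C/C=C/C(=O)OCC | intermediate
11 | (2E,4E,6E)-8-methylnona-2,4,6-trienamide | CC(C)/C=C/C=C/C=C/C(N)=O | intermediate
12 | (2E,4E,6E)-8-methyl-N-{(1R,5R,6S)-2-oxo-5-[(triethylsilyl)oxy]-5-[(triisopropylsilyl)ethynyl]-7-oxabicyclo[4.1.0]hept-3-en-3-yl}nona-2,4,6-trienamide | CC(C)/C=C/C=C/C=C/C(=O)NC1=C[C@@](O[Si](CC)(CC)CC)(C#C[Si](C(C)C)(C(C)C)C(C)C)[C@H]2O[C@H]2C1=O | intermediate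
13 | (2E,4E,6E)-N-[(1R,5R,6S)-5-ethynyl-5-hydroxy-2-oxo-7-oxabicyclo[4.1.0]hept-3-en-3-yl]-8-methylnona-2,4,6-trienamide | CC(C)/C=C/C=C/C=C/C(=O)NC1=C[C@@](O)(C#C)[C@H]2O[C@H]2C1=O | intermediate
14 | (2E,4E,6E)-N-{(1R,5R,6S)-5-hydroxy-2-oxo-5-[(E)-2-(tributylstannyl)ethenyl]-7-oxabicyclo[4.1.0]hept-3-en-3-yl}-8-methylnona-2,4,6-trienamide | CC(C)/C=C/C=C/C=C/C(=O)NC1=C[C@@](O)(/C=C/[Sn](CCCC)(CCCC)CCCC)[C@H]2O[C@H]2C1=O | intermediate
15 | cyclopentane-1,3-dione | O=C1CCC(=O)C1 | starting material
16 | 2-nitrocyclopentane-1,3-dione (enol form) | O=C1CCC(O)=C1[N+](=O)[O-] | intermediate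
17 | 2-amino-3-hydroxycyclopent-2-en-1-one hydrochloride | NC1=C(O)CCC1=O.Cl | intermediate
18 | glutaconaldehyde potassium salt (potassium (1E,3E)-5-oxopenta-1,3-dien-1-olate) | [K+].[O-]/C=C/C=C/C=O | starting material
19 | (2E,4E)-5-bromopenta-2,4-dienal | Br/C=C/C=C/C=O | intermediate
20 | (2E,4E)-5-bromopenta-2,4-dienoic acid | Br/C=C/C=C/C(=O)O | intermediate
21 | (2E,4E)-5-bromopenta-2,4-dienoyl chloride | Br/C=C/C=C/C(Cl)=O | intermediate (not isolated)
22 | (2E,4E)-5-bromo-N-(2-hydroxy-5-oxocyclopent-1-en-1-yl)penta-2,4-dienamide | Br/C=C/C=C/C(=O)NC1=C(O)CCC1=O | intermediate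
23 | (2E,4E,6E)-N-[(1R,5S,6S)-5-hydroxy-5-{(1E,3E,5E)-7-[(2-hydroxy-5-oxocyclopent-1-en-1-yl)amino]-7-oxohepta-1,3,5-trien-1-yl}-2-oxo-7-oxabicyclo[4.1.0]hept-3-en-3-yl]-8-methylnona-2,4,6-trienamide | CC(C)/C=C/C=C/C=C/C(=O)NC1=C[C@@](O)(/C=C/C=C/C=C/C(=O)NC2=C(O)CCC2=O)[C@H]2O[C@H]2C1=O | target

## Step count and least certain steps

Total: 15 steps. Longest linear sequence: 8 steps (steps 1, 2, 3, 4, 7, 8, 9, 15).

**Step 3 (key step, proposed new method).** The catalyst may discriminate poorly between the two arms, the anti face preference may erode if the silyloxy group shields less than expected, or a second epoxidation may occur. The fallback uses known chemistry, sets out from 5 and returns at 6. A desymmetrising conjugate reduction of the dienone with a chiral rhodium hydride catalyst (Rh(iPr-Phebox)(OAc)2(H2O), (EtO)2MeSiH), an established reaction of 4,4-disubstituted cyclohexadienones, saturates the arm that will later carry nitrogen and gives (S)-4-[(triethylsilyl)oxy]-4-[(triisopropylsilyl)ethynyl]cyclohex-2-en-1-one F1. Alkaline epoxidation of the remaining enone (tBuOOH, benzyltrimethylammonium hydroxide) goes anti to the silyloxy group, as is usual for 4-silyloxycyclohexenones, to give (1R,5R,6S)-5-[(triethylsilyl)oxy]-5-[(triisopropylsilyl)ethynyl]-7-oxabicyclo[4.1.0]heptan-2-one F2. Enolisation toward the only CH2 side (LiN(SiMe3)2, Me3SiCl) gives the trimethylsilyl enol ether F3, and Saegusa–Ito oxidation with Pd(OAc)2 in MeCN restores the enone and delivers 6.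

**Step 7.** C–N bond formation with the weakly nucleophilic polyene amide may be slow, allowing loss of iodine by hydrodehalogenation and base-induced degradation of the epoxy ketone to compete. The fallback sets out from 7 and returns at 12. A better nitrogen partner, tert-butyl carbamate, is coupled under palladium catalysis (Pd2(dba)3, Xantphos, Cs2CO3) to give tert-butyl N-{(1R,5R,6S)-2-oxo-5-[(triethylsilyl)oxy]-5-[(triisopropylsilyl)ethynyl]-7-oxabicyclo[4.1.0]hept-3-en-3-yl}carbamate F4. The carbamate is cleaved without protic acid (Me3SiOTf, 2,6-lutidine, then MeOH) to give (1R,5R,6S)-3-amino-5-[(triethylsilyl)oxy]-5-[(triisopropylsilyl)ethynyl]-7-oxabicyclo[4.1.0]hept-3-en-2-one F5. This is acylated at once (pyridine, CH2Cl2, 0 °C) with (2E,4E,6E)-8-methylnona-2,4,6-trienoyl chloride F7, made from 10 by saponification (LiOH) to (2E,4E,6E)-8-methylnona-2,4,6-trienoic acid F6 and treatment with (COCl)2, giving 12.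

**Step 9.** Conjugate reduction of the amido enone or reductive opening of the epoxy ketone by palladium hydride and tin hydride may compete with alkyne hydrostannation, and some tin may go to the internal carbon. The fallback sets out from 13 and returns at 23. Platinum-catalysed hydrosilylation (Pt2[(CH2=CHSiMe2)2O]3, tBu3P, (EtO)3SiH), which leaves ketones and oxiranes alone, gives (2E,4E,6E)-N-{(1R,5R,6S)-5-hydroxy-2-oxo-5-[(E)-2-(triethoxysilyl)ethenyl]-7-oxabicyclo[4.1.0]hept-3-en-3-yl}-8-methylnona-2,4,6-trienamide F8. Fluoride-promoted Hiyama coupling with 22 (Pd2(dba)3, Bu4NF, THF) then gives 23, replacing both steps 9 and 15.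

**Step 1.** Electron transfer from the acetylide to the quinone and double addition may cut into the mono-adduct. The fallback sets out from 3 and returns at 4. Acetylide 3 is added to commercial 4,4-dimethoxycyclohexa-2,5-dien-1-one, which has a single carbonyl, to give 4,4-dimethoxy-1-[(triisopropylsilyl)ethynyl]cyclohexa-2,5-dien-1-ol F9; mild aqueous acid (oxalic acid, THF–H2O) hydrolyses the ketal to 4.

## Further compounds

F1 | step 3 | (S)-4-[(triethylsilyl)oxy]-4-[(triisopropylsilyl)ethynyl]cyclohex-2-en-1-one | C1C[C@@](O[Si](CC)(CC)CC)(C#C[Si](C(C)C)(C(C)C)C(C)C)C=CC1=O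
F2 | step 3 | (1R,5R,6S)-5-[(triethylsilyl)oxy]-5-[(triisopropylsilyl)ethynyl]-7-oxabicyclo[4.1.0]heptan-2-one | C1C[C@@](O[Si](CC)(CC)CC)(C#C[Si](C(C)C)(C(C)C)C(C)C)[C@H]2O[C@H]2C1=O
F3 | step 3 | {[(1R,5R,6S)-5-[(triethylsilyl)oxy]-5-[(triisopropylsilyl)ethynyl]-7-oxabicyclo[4.1.0]hept-2-en-2-yl]oxy}trimethylsilane | C1C[C@@](O[Si](CC)(CC)CC)(C#C[Si](C(C)C)(C(C)C)C(C)C)[C@H]2O[C@H]2C(O[Si](C)(C)C)=1
F4 | step 7 | tert-butyl N-{(1R,5R,6S)-2-oxo-5-[(triethylsilyl)oxy]-5-[(triisopropylsilyl)ethynyl]-7-oxabicyclo[4.1.0]hept-3-en-3-yl}carbamate | CC(C)(C)OC(=O)NC1=C[C@@](O[Si](CC)(CC)CC)(C#C[Si](C(C)C)(C(C)C)C(C)C)[C@H]2O[C@H]2C1=O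
F5 | step 7 | (1R,5R,6S)-3-amino-5-[(triethylsilyl)oxy]-5-[(triisopropylsilyl)ethynyl]-7-oxabicyclo[4.1.0]hept-3-en-2-one | NC1=C[C@@](O[Si](CC)(CC)CC)(C#C[Si](C(C)C)(C(C)C)C(C)C)[C@H]2O[C@H]2C1=O
F6 | step 7 | (2E,4E,6E)-8-methylnona-2,4,6-trienoic acid | CC(C)/C=C/C=C/C=C/C(=O)O
F7 | step 7 | (2E,4E,6E)-8-methylnona-2,4,6-trienoyl chloride | CC(C)/C=C/C=C/C=C/C(Cl)=O
F8 | step 9 | (2E,4E,6E)-N-{(1R,5R,6S)-5-hydroxy-2-oxo-5-[(E)-2-(triethoxysilyl)ethenyl]-7-oxabicyclo[4.1.0]hept-3-en-3-yl}-8-methylnona-2,4,6-trienamide | CC(C)/C=C/C=C/C=C/C(=O)NC1=C[C@@](O)(/C=C/[Si](OCC)(OCC)OCC)[C@H]2O[C@H]2C1=O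
F9 | step 1 | 4,4-dimethoxy-1-[(triisopropylsilyl)ethynyl]cyclohexa-2,5-dien-1-ol | COC1(OC)C=CC(O)(C#C[Si](C(C)C)(C(C)C)C(C)C)C=C1
A1 | alternative 1 | (2E,4E,6E)-N-(6,6-dimethoxy-3-oxocyclohexa-1,4-dien-1-yl)-8-methylnona-2,4,6-trienamide | CC(C)/C=C/C=C/C=C/C(=O)NC1=CC(=O)C=CC1(OC)OC
A2 | alternative 1 | (2E,4E,6E)-N-[(1S,6R)-5,5-dimethoxy-2-oxo-7-oxabicyclo[4.1.0]hept-3-en-4-yl]-8-methylnona-2,4,6-trienamide | CC(C)/C=C/C=C/C=C/C(=O)NC1=CC(=O)[C@H]2O[C@H]2C1(OC)OC
A3 | alternative 1 | (2E,4E,6E)-N-{(1R,5S,6S)-5-hydroxy-2,2-dimethoxy-5-[(E)-2-(tributylstannyl)ethenyl]-7-oxabicyclo[4.1.0]hept-3-en-3-yl}-8-methylnona-2,4,6-trienamide (hydroxyl syn to the oxirane) | CC(C)/C=C/C=C/C=C/C(=O)NC1=C[C@](O)(/C=C/[Sn](CCCC)(CCCC)CCCC)[C@H]2O[C@H]2C1(OC)OC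
A4 | alternative 2 | 1-[(triisopropylsilyl)ethynyl]cyclohexa-1,3-diene | C1(C#C[Si](C(C)C)(C(C)C)C(C)C)=CC=CCC1
A5 | alternative 2 | rac-(1R,5R,6S)-5-hydroxy-5-[(triisopropylsilyl)ethynyl]-7-oxabicyclo[4.1.0]heptan-2-one (racemate, one enantiomer drawn) | C1C[C@@](O)(C#C[Si](C(C)C)(C(C)C)C(C)C)[C@H]2O[C@H]2C1=O
A6 | alternative 3 | meso-2,3:5,6-diepoxy-4-[(triethylsilyl)oxy]-4-[(triisopropylsilyl)ethynyl]cyclohexan-1-one (both oxiranes anti to the silyloxy group) | [C@H]13O[C@H]1[C@@](O[Si](CC)(CC)CC)(C#C[Si](C(C)C)(C(C)C)C(C)C)[C@H]2O[C@H]2C3=O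
A7 | alternative 3 | (1R,5R,6S)-3-azido-5-[(triethylsilyl)oxy]-5-[(triisopropylsilyl)ethynyl]-7-oxabicyclo[4.1.0]hept-3-en-2-one | [N-]=[N+]=NC1=C[C@@](O[Si](CC)(CC)CC)(C#C[Si](C(C)C)(C(C)C)C(C)C)[C@H]2O[C@H]2C1=O
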